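**The question.** Rank these flasks by the share of target in what became target or over-reaction product, early and late.

| setting | north | north-east | Sunday's | Saturday's | Thursday's | Monday's |
|---|---|---|---|---|---|---|
| starting material | 0.11 M | 1.4 M | 0.30 M | 0.20 M | 1.0 M | 0.080 M |
| remark | run made earlier | run made earlier |  |  |  |  |
| time |  |  | 2.0 min | 2.0 min | 2.0 min | 2.0 min |

- north (time / s: target / %, over-reaction product / %, starting material / %): 20.0: 0, 0, 77; 40.0: 0, 2, 65; 60.0: 1, 0, 57; 80.0: 0, 0, 51
- north-east (time / s: target / %, over-reaction product / %, starting material / %): 10.0: 2, 1, 85; 30.0: 65, 17, 2; 50.0: 50, 40, 1; 80.0: 29, 59, 0

(scatter of a reading: 1.5 percentage points)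

* ranking by share of target in all that became target or over-reaction product, from high to low, at 2.0 min (Sunday's / Saturday's / Thursday's / Monday's)
* the same order at 25 s (Sunday's / Saturday's / Thursday's / Monday's)
* the share of target in all that became target or over-reaction product of the flask you put first, at 2.0 min
* the share of target in all that became target or over-reaction product of the flask you put last, at 2.0 min

**Main step.** Start with target making more target from starting material, after a slow direct step seeds it. In the north-east run, the ratio of converted to remaining starting material grows at 0.353 s⁻¹. This is a rough reading, since it rests on small percentages. Divide by the 1.19 M of free starting material at 10.0 s. That gives a constant of 0.297 M⁻¹ s⁻¹. With this step by itself, no over-reaction product forms, so the share does not fall.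

**Add loss.** Now let target decay. In the north-east run, target falls from 50 % to 29 % with starting material near 1 %, so target is lost at 0.0182 s⁻¹. Per target, the gain is in proportion to free starting material and the loss is at a fixed rate. Divide the loss constant by the growth constant: 0.0612 M. Call this free amount, where target is made as fast as it is used, the break-even level. Free starting material over this level gives making over using.

**Add parking.** The north run shows starting material at 51 % by 80.0 s, with target near 0 %, so the dormant form takes up the difference. Scaled to this fraction, Sunday's flask holds 0.153 M free, above the level. Monday's flask holds 0.0408 M, below it. Thursday's flask, scaled from the north-east run at 30.0 s, drops to 0.0200 M, below it after its burst. My reckoning puts Sunday's first and Thursday's last at 2.0 min. At 25 s, I rank by growth speed, so by charge from high to low.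

**The forecast.** It gives Sunday's > Saturday's > Monday's > Thursday's at 2.0 min, with 57 % and 21 %, and Thursday's > Sunday's > Saturday's > Monday's at 25 s. For Thursday's flask it says “the burst ends near 25 s and target then decays”.

**The result.** The flasks give Sunday's > Saturday's > Monday's > Thursday's, with 57.9 % and 21.6 %, and Thursday's > Sunday's > Saturday's > Monday's. Both orders match the forecast.

    starting material + target → 2 target (k = 0.379 M⁻¹ s⁻¹)
    starting material → target (k = 6.80 × 10⁻⁵ s⁻¹)
    target → over-reaction product (k = 0.0191 s⁻¹)
    starting material ⇌ dormant form (K = 1.25, k = 0.0143 s⁻¹)

**Level reused.** Take Thursday's flask at 2.00 min. Its 0.0142 M of free starting material is 0.232 of the break-even level, and the simulated making over using is 0.282. Leave Thursday's flask until 3.0 min. Its 0.0155 M free is 0.253 of the level, and target falls to 8.44 %, with a share of 9.17 %. Sunday's flask stands at 57.9 % at 2.00 min in part because dormant form returns to starting material and because the reading comes at that time: without that return its share is 44.4 %, and at 20.0 min it is 0.0665 %.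

The earlier runs and the new flask were generated by integration with constants of no real substance, noise included.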